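The runs were generated by integration for an exercise, and the scatter is random.

At early times the gamma run held target and hardly any isomer of the product: 5.2% against 0% at 0.500 min. By 6.00 min it read 52.2% against 7.2%. So I took the isomer to form from target, in one first-order step with constant k.

| setting | gamma | epsilon | theta | dawn | noon | autumn | spring |
|---|---|---|---|---|---|---|---|
| substrate | 0.047 M | 0.024 M | 0.035 M | 0.047 M | 0.047 M | 0.047 M | 0.047 M |
| reagent | 1.2 equiv | 1.2 equiv | 1.2 equiv | 1.20 equiv | 1.20 equiv (fed, over 8.00 min) | 1.20 equiv | 1.20 equiv |
| free catalyst | 1 mol% | 1 mol% | 1 mol% | 1 mol% | 1 mol% | 1 mol% | 1 mol% |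
| remark | run made earlier | run made earlier | run made earlier | a closed flask charged with all of it at once and left for 10 min | a stirred flask in which reagent is dosed at a steady rate over 8.00 min without added volume, worked up at 10 min | a tube with plug flow, the mixed feed as stated, residence time 10 min | one stirred flow tank at steady state, fed with the mixture as stated, mean residence time 10 min |
| time |  |  |  | 10 min | 10 min | 10 min |  |

| run | time / min | target / % | isomer of the product / % | substrate / % |
|---|---|---|---|---|
| gamma | 0.500 | 5.2 | 0 | 93.5 |
| gamma | 0.667 | 7.7 | 0.5 | 91.7 |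
| gamma | 1.00 | 11.5 | 0.3 | 87.1 |
| gamma | 1.50 | 16.8 | 0 | 82.7 |
| gamma | 2.50 | 25.5 | 1.9 | 71.1 |
| gamma | 4.00 | 38.7 | 3.2 | 56.7 |
| gamma | 6.00 | 52.2 | 7.2 | 38.9 |
| epsilon | 0.833 | 6.6 | 0.2 | 92.1 |
| epsilon | 1.50 | 11.2 | 0 | 87.8 |
| epsilon | 2.50 | 18.5 | 0.9 | 79.0 |
| epsilon | 3.00 | 21.9 | 1.1 | 75.0 |
| epsilon | 4.00 | 27.8 | 2.1 | 67.8 |
| epsilon | 5.00 | 32.5 | 4.7 | 61.8 |
| epsilon | 6.00 | 37.9 | 4.8 | 55.9 |
| theta | 0.333 | 3.5 | 0 | 95.9 |
| theta | 1.00 | 9.5 | 0.5 | 88.9 |
| theta | 1.50 | 13.4 | 0.9 | 84.8 |
| theta | 2.50 | 23.5 | 1.3 | 75.4 |
| theta | 4.00 | 34.1 | 3.5 | 61.3 |
| theta | 5.00 | 40.9 | 5.1 | 53.3 |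
| theta | 6.00 | 46.2 | 6.2 | 46.5 |

(scatter of a reading: 0.5 percentage points)

- the stated concentrations are those of everything mixed, before any reaction; amounts are the same in each set-up
- the feed brings no volume worth counting
- the earlier runs were made in a closed, stirred flask

- the set-up with the highest share of target in all that became target or isomer of the product, at the outlet or at the end ("none" if the first two lie within 2 percentage points) (dawn / noon / autumn / spring / none)
- share of target in all that became target or isomer of the product, at the outlet or at the end, dawn
- share of target in all that became target or isomer of the product, at the outlet or at the end, noon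
- share of target in all that became target or isomer of the product, at the outlet or at the end, autumn
- share of target in all that became target or isomer of the product, at the outlet or at the end, spring

If p and e are the fractions of the charge present as target and isomer, and a is the mean age of the target, then e/p is about k·a for a one-way step, while e is small against p. A steady making of target gives a equal to half the elapsed time. The three runs at 6.00 min then read k as 0.0460 min⁻¹, 0.0422 min⁻¹ and 0.0447 min⁻¹, though the gamma charge was twice the epsilon charge. Their mean was 0.0443 min⁻¹.

I folded this into one ageing number, a Damköhler number: N = k·t = 0.443, the time in the flask measured in lifetimes of target. Each set-up then adds a factor f, the mean age over the time: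

share = 1/(1 + f·N)

dawn, autumn: f = 0.5, share 81.9%

noon: f = 1/3, share 87.1%

spring: f = 1, share 69.3%

For noon I assumed that target forms in step with the reagent fed, so its making rises from nothing, and I let that rise run over the whole time, though the feed stops at 8.00 min. My noon therefore came first, by more than the margin.

The forecast gave 78% for dawn, 81% for noon, 78% for autumn and 70% for spring. For noon its ground was that “Dosing delays product formation, so product is younger”. Its dawn stood lower than mine, but it also named noon.

The flask gave 80.6% for dawn, 84.9% for noon, 80.6% for autumn and 76.8% for spring, so noon came first.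

    target ⇌ isomer of the product (K = 0.790, k = 0.0488 min⁻¹)
    reagent + catalyst intermediate A → catalyst intermediate B (k = 544 M⁻¹ min⁻¹)
    substrate + free catalyst → catalyst intermediate A (k = 7740 M⁻¹ min⁻¹)
    catalyst intermediate B ⇌ free catalyst + target (K = 0.0512 M, k = 20.6 min⁻¹)

One number was not enough. In noon, N/3 was 0.148 and the flask's isomer over target was 0.178. In spring, N was 0.443 and the flask's ratio was 0.302. The flask has what N has not, a way back from isomer to target: noon left until 100 min stood at a share of 55.9%. Then I took noon with 0.4 mol% of free catalyst. N holds no catalyst, so the reckoning stayed at 0.148 and 87.1%. That flask gave a ratio of 0.172 and a share of 85.4%, with target at 26.6%.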